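## Structural features

Juglanin A is a cyclic diaryl ether heptanoid. Two benzene rings are joined twice, by one ether oxygen and by a seven-carbon chain (C1 on ring B to C7 on ring A) with a ketone at C5, which closes a 15-membered ring. Ring A is 1,3,4-trisubstituted: it carries C7, the bridging oxygen meta to C7, and a methoxy group next to that oxygen. Ring B carries four substituents in a row (bridging oxygen, methoxy, free hydroxyl, C1) with the chain para to the bridging oxygen, so the macrocycle is a meta,para-cyclophane. There is no stereocentre, so no two stereocentres stand next to each other and nothing has to be set or preserved. The fragile points are the enolisable ketone, the two electron-rich arenes and the free phenol beside C1, which is acidic, oxidisable, a hydrogen-atom donor and placed to close a dihydrobenzofuran onto any activated C2. The intermediates add a vinyl ketone and a primary iodide to that list. The real difficulty is closing a 15-membered ring that contains two rigid arenes without oligomerisation, and placing three different oxygen substituents plus the carbon arm correctly on ring B. The key step uses the C5 carbonyl: with C3–C4 drawn as a double bond, the ring A arm C7–C6–C5(=O)–C4=C3 is a vinyl ketone with an electrophilic terminus C3, while C2 on the short ring B arm can become a nucleophilic primary radical from a C–I bond. The bond C2–C3 then forms in the flexible middle of the chain, away from both arenes.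

## Logic of the disconnections

19 is taken back to 18 by putting silicon back on the ring B oxygen (O–Si bond). The phenol must be masked during ring closure, because its O–H bond would quench the C2 radical and its anion would displace a leaving group on C2. Nothing is gained in skeleton, but the last forward step becomes a mild unmasking. The demand is that the cleavage spares the ketone and the diaryl ether.

18 is cut at C2–C3 to give 17. The cut is placed there because the C5 carbonyl makes C3 an acceptor carbon and C2 can carry a radical, and because the bond lies mid-chain, remote from both rings. The gain is large: the macrocycle becomes an open diaryl ether with a two-carbon arm on ring B and a five-carbon arm on ring A. The forward step must close the ring faster than the radical is reduced, must attack the terminal alkene carbon only, and must find no weak X–H bond near C2.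

17 is cut at C4–C5, the vinyl–acyl bond, to give 14 and 15. This places the most labile group, the vinyl ketone, in the last step before ring closure, and lets C5 travel from the start as a robust N-methoxy-N-methyl amide. The forward step must add to the amide much faster than it touches the primary iodide, must stop at the ketone stage, and must be quenched so that the liberated hydroxylamine cannot add to the enone.

14 is taken back to 13 (C2–I from C2–OH) and 13 to 11 (C2–OH from cleavage of the C2=C bond of an allyl group, with loss of the terminal carbon). An allyl group is what a Claisen rearrangement delivers, and removing its terminal carbon leaves exactly the two-carbon arm. The forward oxidant must distinguish one alkene from two electron-rich arenes. The ring B oxygen must already be silylated, so that an activated C2 never faces a free ortho hydroxyl.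

11 is taken back to 10 (O–Si), 10 through 9 to 8 (the ring B carbon–C1 bond is traded for an O–allyl bond by a [3,3] shift), and 8 to 6 and 7 (O–CH2 bond). The rearrangement places the carbon arm ortho to the hydroxyl at the only free ortho carbon, which fixes the 1,2,3,4 pattern of ring B without a directing group. The demands are migration to the ortho and not the para carbon, and survival of the amide at the temperature needed.

6 is cut at the bond between the ring A carbon and the bridging oxygen to give 4 and 5. This divides the molecule into its two rings. Since 5 is symmetric, either hydroxyl gives the same product and no protecting group is needed. The forward coupling must join two ortho-substituted partners and stop after one arylation.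

4 is taken back to 2 (amide C–N) and 2 to 1 (aryl C–Br). The methoxy group of 1 directs the halogen to the carbon that later bears the bridging oxygen, so ring A needs no further adjustment. The only demand is monobromination ortho to the methoxy group.

## Other disconnections considered

Alternative 1: Ring A is taken apart at two of its bonds into a 2-pyrone diene and a terminal alkyne, giving the pyrone alkyne A1. In the forward step, heating A1 would bring about an intramolecular [4+2] cycloaddition of the pyrone (C3 to the alkyne CH, C6 to the internal alkyne carbon) followed by loss of CO2. This would create ring A and the macrocycle together as the benzyl ether ketal A2.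
- In favour: two carbon–carbon bonds and two rings arise in one metal-free, neutral step, and the adjacent methoxy and aryloxy groups of ring A are written into the pyrone. In bonds and rings formed per step it is better than the chosen plan (two and two against one and one).
- Against: a 3-aryloxy-4-methoxy-2-pyrone is an electron-rich diene and an unactivated terminal alkyne is a weak partner, so high temperatures would be expected. The regiochemistry is held only by the tether: the tethered alkyne carbon must bond to the far pyrone carbon, and the opposite orientation would give an ortho-linked ring isomer. In the chosen plan the polarity of radical and enone fixes the site of attack.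
- Step economy: the pyrone ether and the whole C1–C7 chain plus alkyne must be built on ring B, whereas the chosen plan buys both arenes ready-made. After A2, two unmaskings (ketal hydrolysis, hydrogenolysis) are needed against one after 18.
- Equal points: both closures need dilution, and neither creates a stereocentre.

Alternative 2: The bond between ring A and C7 is cut, giving the bromoarene alkene A3 with C5 held as a silyl ether. In the forward step, 9-BBN would add to the terminal alkene to give the alkylborane A4, and zerovalent palladium (generated from Pd(dppf)Cl2, with Cs2CO3 as base) would couple boron-bearing C7 with the ring A bromide to give the macrocycle A5.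
- In favour: the sp2–sp3 coupling is tolerant and well understood, and anti-Markovnikov hydroboration fixes boron on C7. Closure does not compete with a chain-transfer step, and no vinyl ketone or alkyl iodide has to be handled. On these mechanistic points it is better than the chosen plan.
- Against: a ketone cannot be present during hydroboration, so C5 must be carried as a protected alcohol. This adds a meaningless stereocentre and three operations after A5 (desilylation, oxidation, acetal cleavage) against one after 18.
- Structure: the full seven-carbon chain must be built on ring B, and ring A needs a bromine para to its methoxy group that survives the diaryl ether coupling, so two halogens must be differentiated. Ring closure also takes place at an arene carbon, where cyclophane strain is felt most, and not in mid-chain.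
- Equal points: ring size and the need for dilution are the same.

Alternative 3: The chain is cut at C3–C4 as an alkene, giving the diene A6 with a but-3-enyl arm on ring B and the same vinyl ketone arm as in 17. In the forward step, (H2IMes)(PCy3)Cl2Ru=CHPh (the second-generation Grubbs catalyst) would join the two termini with loss of ethylene and give the macrocyclic E-enone A7. Hydrogenation over palladium on carbon would then saturate C3=C4 and cleave the benzyl ether in one operation to give 19.
- In favour: the closure is catalytic and reversible, so oligomers can in principle be corrected, which the irreversible radical closure cannot do. A benzyl ether is allowed because no radical is involved. The one-step finish equals that of the chosen plan.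
- Against: ring B needs a four-carbon arm, and the Claisen rearrangement delivers three carbons, so a one-carbon homologation of about three steps or another ring B construction is needed. A7 must also hold a trans double bond inside an already constrained meta,para-cyclophane, whereas 18 is closed with sp3 carbons at C2 to C4.
- Overall: mechanistically it is the equal or the better of the chosen plan, and it loses only on the extra steps to A6 and on the strain of the unsaturated ring.

Key step: step 10

Remark on the chemistry: precursor and product were checked atom by atom (15-membered ring, chain meta to the bridging oxygen on ring A and para to it on ring B). The ring B oxygen is carried as a tert-butyldimethylsilyl ether, not as an acetate. An aryl acetate would not survive the vinyl Grignard step, and putting it on last would expose a free ortho phenol to an activated C2 (dihydrobenzofuran closure) and the vinyl ketone to acylation bases. Like an acetate, the silyl ether offers the C2 radical no weak C–H bond.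

Assumption: the macrocycle is treated as achiral and conformationally mobile, so no planar chirality has to be controlled.

## Route

Step 1
Reactants: 1 3-(4-methoxyphenyl)propanoic acid
Product: 2 3-(3-bromo-4-methoxyphenyl)propanoic acid
Conditions: Br2 (1.05 equiv), AcOH, rt
Reagents that add atoms: bromine, BrBr
Why: Electrophilic aromatic bromination; the methoxy group is the strongest director and its para position is blocked by the side chain, so bromine should enter ortho to it, at the carbon that later carries the bridging oxygen.

Step 2
Reactants: 2 3-(3-bromo-4-methoxyphenyl)propanoic acid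
Product: 4 3-(3-bromo-4-methoxyphenyl)-N-methoxy-N-methylpropanamide, via acyl imidazolide 3 (not isolated)
Conditions: CDI (1.1 equiv), CH2Cl2, rt; then MeNH(OMe)·HCl (1.3 equiv), rt
Reagents that add atoms: N,O-dimethylhydroxylamine hydrochloride, CNOC.Cl; 1,1'-carbonyldiimidazole, O=C(n1ccnc1)n1ccnc1 (its imidazole stays only in intermediate 3)
Why: Carboxyl activation as the acyl imidazole followed by aminolysis is a standard Weinreb amide synthesis; the aryl bromide and the methyl ether are inert.

Step 3
Reactants: 4 3-(3-bromo-4-methoxyphenyl)-N-methoxy-N-methylpropanamide; 5 2-methoxyresorcinol (2-methoxybenzene-1,3-diol)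
Product: 6 3-[3-(3-hydroxy-2-methoxyphenoxy)-4-methoxyphenyl]-N-methoxy-N-methylpropanamide
Conditions: 5 (3 equiv), CuI (10 mol %), N,N-dimethylglycine·HCl (30 mol %), Cs2CO3 (3 equiv), 1,4-dioxane, 100 °C, Ar
Reagents that add atoms: none
Why: Ligand-accelerated Ullmann diaryl ether synthesis with monovalent copper tolerates ortho substituents on both partners; the two hydroxyls of 5 are equivalent, and an excess of 5 should hold the reaction at mono-arylation.

Step 4
Reactants: 6 3-[3-(3-hydroxy-2-methoxyphenoxy)-4-methoxyphenyl]-N-methoxy-N-methylpropanamide; 7 allyl bromide
Product: 8 N-methoxy-3-{4-methoxy-3-[2-methoxy-3-(prop-2-en-1-yloxy)phenoxy]phenyl}-N-methylpropanamide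
Conditions: K2CO3, acetone, reflux
Reagents that add atoms: allyl bromide 7, C=CCBr
Why: Williamson O-alkylation of the phenoxide with a reactive allylic halide; no other acidic or nucleophilic site competes.

Step 5
Reactants: 8 N-methoxy-3-{4-methoxy-3-[2-methoxy-3-(prop-2-en-1-yloxy)phenoxy]phenyl}-N-methylpropanamide
Product: 10 3-{3-[3-hydroxy-2-methoxy-4-(prop-2-en-1-yl)phenoxy]-4-methoxyphenyl}-N-methoxy-N-methylpropanamide, via Claisen dienone 9 (not isolated)
Conditions: PhNEt2, 190 °C, sealed tube, Ar
Reagents that add atoms: none
Why: Aromatic Claisen rearrangement; the [3,3] shift should deliver the allyl group to the only free ortho carbon (the other bears the methoxy group), which is the carbon para to the bridging oxygen, and dienone 9 then tautomerises to the phenol. The basic amine solvent suppresses acid-catalysed ring closure of the ortho-allyl phenol.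

Step 6
Reactants: 10 3-{3-[3-hydroxy-2-methoxy-4-(prop-2-en-1-yl)phenoxy]-4-methoxyphenyl}-N-methoxy-N-methylpropanamide
Product: 11 3-{3-[3-(tert-butyldimethylsilyloxy)-2-methoxy-4-(prop-2-en-1-yl)phenoxy]-4-methoxyphenyl}-N-methoxy-N-methylpropanamide
Conditions: TBSCl, imidazole, DMF, rt to 40 °C
Reagents that add atoms: tert-butyldimethylsilyl chloride, CC(C)(C)[Si](C)(C)Cl
Why: Standard silylation of a phenol; the group is placed here so that the ring B oxygen is never free once C2 becomes electrophilic, and it survives borohydride, phosphine–iodine, Grignard and radical conditions.

Step 7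
Reactants: 11 3-{3-[3-(tert-butyldimethylsilyloxy)-2-methoxy-4-(prop-2-en-1-yl)phenoxy]-4-methoxyphenyl}-N-methoxy-N-methylpropanamide
Product: 13 3-{3-[3-(tert-butyldimethylsilyloxy)-4-(2-hydroxyethyl)-2-methoxyphenoxy]-4-methoxyphenyl}-N-methoxy-N-methylpropanamide, via secondary ozonide 12 (not isolated)
Conditions: O3, CH2Cl2, −78 °C (Sudan Red 7B end point); then NaBH4, MeOH, −78 to 0 °C
Reagents that add atoms: ozone, [O-][O+]=O
Why: Ozonolysis of the terminal alkene with reductive work-up excises the terminal carbon and gives the 2-arylethanol directly; the indicator dye stops ozone before it reaches the arenes, and NaBH4 at 0 °C leaves the amide and the aryl silyl ether alone.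

Step 8
Reactants: 13 3-{3-[3-(tert-butyldimethylsilyloxy)-4-(2-hydroxyethyl)-2-methoxyphenoxy]-4-methoxyphenyl}-N-methoxy-N-methylpropanamide
Product: 14 3-{3-[3-(tert-butyldimethylsilyloxy)-4-(2-iodoethyl)-2-methoxyphenoxy]-4-methoxyphenyl}-N-methoxy-N-methylpropanamide
Conditions: PPh3, I2, imidazole, CH2Cl2, 0 °C to rt
Reagents that add atoms: iodine, II
Why: Appel iodination of a primary alcohol through the alkoxyphosphonium ion; the silylated ring B oxygen cannot compete with iodide for C2, and no Michael acceptor is present yet to be attacked by phosphine or imidazole.

Step 9
Reactants: 14 3-{3-[3-(tert-butyldimethylsilyloxy)-4-(2-iodoethyl)-2-methoxyphenoxy]-4-methoxyphenyl}-N-methoxy-N-methylpropanamide; 15 vinylmagnesium bromide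
Product: 17 5-{3-[3-(tert-butyldimethylsilyloxy)-4-(2-iodoethyl)-2-methoxyphenoxy]-4-methoxyphenyl}pent-1-en-3-one, via magnesium hemiaminal chelate 16 (not isolated)
Conditions: 15 (1.5 equiv), THF, −40 to 0 °C; inverse quench into 1 M HCl, 0 °C
Reagents that add atoms: vinylmagnesium bromide 15, C=C[Mg]Br
Why: Weinreb ketone synthesis; the five-membered magnesium chelate 16 holds the tetrahedral stage until work-up, so a single vinyl group is delivered. Uncatalysed attack of a vinyl Grignard reagent on a primary iodide is slow at these temperatures, and the cold acidic inverse quench keeps the released hydroxylamine protonated and off the enone.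

Step 10
Reactants: 17 5-{3-[3-(tert-butyldimethylsilyloxy)-4-(2-iodoethyl)-2-methoxyphenoxy]-4-methoxyphenyl}pent-1-en-3-one
Product: 18 O-(tert-butyldimethylsilyl)juglanin A (the 15-membered diaryl ether ketone with the ring B oxygen silylated)
Conditions: (Me3Si)3SiH (1.3 equiv) and AIBN (0.3 equiv) in PhMe by syringe pump over 10 h, to 17 (2 mM) in PhMe, 85 °C, Ar
Reagents that add atoms: none
Why: The silyl radical of the AIBN-started chain abstracts iodine from C2, and the resulting primary 2-arylethyl radical adds to C3, the unsubstituted terminus of the vinyl ketone, forming the C2–C3 bond. The adduct is an α-keto radical at C4, stabilised by the C5 carbonyl; it takes hydrogen from the silane, regenerates the silyl radical, and leaves C5 at the ketone oxidation level. The closest known reaction type is the free-radical macrocyclization of ω-iodoalkyl vinyl ketones and acrylates under Bu3SnH or (Me3Si)3SiH, an intramolecular Giese addition. The single ring is closed in the 15-endo-trig mode, and no stereocentre is formed. Two selectivities are needed: attack at C3 and not C4, and ring closure ahead of reduction of the C2 radical or chain growth of the C4 radical. The first is secured by polarity matching of a nucleophilic alkyl radical with the electron-poor, unhindered alkene terminus, and by the stabilised radical that only endo attack produces. The second is secured by keeping the silane concentration low through slow addition, by the lower hydrogen-donor rate of the silane compared with a tin hydride, and by 2 mM dilution. The silyl ether offers no weak C–H or O–H bond within reach of C2, and silyl radicals take iodine from a primary iodide faster than they add to an enone.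

Step 11
Reactants: 18 O-(tert-butyldimethylsilyl)juglanin A
Product: 19 juglanin A
Conditions: TBAF (1.2 equiv), AcOH (1.2 equiv), THF, 0 °C to rt
Reagents that add atoms: none
Why: Fluoride cleavage of an aryl silyl ether, buffered with acetic acid so that the phenoxide is protonated at once and the enolisable ketone sees no strong base.

## Compound list

1 | 3-(4-methoxyphenyl)propanoic acid | COc1ccc(CCC(=O)O)cc1 | starting material
2 | 3-(3-bromo-4-methoxyphenyl)propanoic acid | COc1ccc(CCC(=O)O)cc1Br | intermediate
3 | 3-(3-bromo-4-methoxyphenyl)-1-(imidazol-1-yl)propan-1-one (acyl imidazolide, not isolated) | COc1ccc(CCC(=O)n2ccnc2)cc1Br | intermediate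
4 | 3-(3-bromo-4-methoxyphenyl)-N-methoxy-N-methylpropanamide | COc1ccc(CCC(=O)N(C)OC)cc1Br | intermediate
5 | 2-methoxyresorcinol (2-methoxybenzene-1,3-diol) | COc1c(O)cccc1O | starting material
6 | 3-[3-(3-hydroxy-2-methoxyphenoxy)-4-methoxyphenyl]-N-methoxy-N-methylpropanamide | COc1ccc(CCC(=O)N(C)OC)cc1Oc1cccc(O)c1OC | intermediate
7 | allyl bromide (3-bromoprop-1-ene) | C=CCBr | starting material
8 | N-methoxy-3-{4-methoxy-3-[2-methoxy-3-(prop-2-en-1-yloxy)phenoxy]phenyl}-N-methylpropanamide | COc1ccc(CCC(=O)N(C)OC)cc1Oc1cccc(OCC=C)c1OC | intermediate
9 | Claisen dienone: 6-allyl-2-methoxy-3-aryloxycyclohexa-2,4-dien-1-one, aryl being the ring A amide unit (racemic, not isolated) | COc1ccc(CCC(=O)N(C)OC)cc1OC1=C(OC)C(=O)C(CC=C)C=C1 | intermediate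
10 | 3-{3-[3-hydroxy-2-methoxy-4-(prop-2-en-1-yl)phenoxy]-4-methoxyphenyl}-N-methoxy-N-methylpropanamide | COc1ccc(CCC(=O)N(C)OC)cc1Oc1ccc(CC=C)c(O)c1OC | intermediate
11 | 3-{3-[3-(tert-butyldimethylsilyloxy)-2-methoxy-4-(prop-2-en-1-yl)phenoxy]-4-methoxyphenyl}-N-methoxy-N-methylpropanamide | COc1ccc(CCC(=O)N(C)OC)cc1Oc1ccc(CC=C)c(O[Si](C)(C)C(C)(C)C)c1OC | intermediate
12 | secondary ozonide of 11: the allyl group replaced by a (1,2,4-trioxolan-3-yl)methyl group (racemic, not isolated) | COc1ccc(CCC(=O)N(C)OC)cc1Oc1ccc(CC2OCOO2)c(O[Si](C)(C)C(C)(C)C)c1OC | intermediate
13 | 3-{3-[3-(tert-butyldimethylsilyloxy)-4-(2-hydroxyethyl)-2-methoxyphenoxy]-4-methoxyphenyl}-N-methoxy-N-methylpropanamide | COc1ccc(CCC(=O)N(C)OC)cc1Oc1ccc(CCO)c(O[Si](C)(C)C(C)(C)C)c1OC | intermediate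
14 | 3-{3-[3-(tert-butyldimethylsilyloxy)-4-(2-iodoethyl)-2-methoxyphenoxy]-4-methoxyphenyl}-N-methoxy-N-methylpropanamide | COc1ccc(CCC(=O)N(C)OC)cc1Oc1ccc(CCI)c(O[Si](C)(C)C(C)(C)C)c1OC | intermediate
15 | vinylmagnesium bromide | C=C[Mg]Br | starting material
16 | bromomagnesium hemiaminal chelate from vinyl addition to the amide carbonyl of 14 (racemic, not isolated) | COc1ccc(CCC(C=C)(O[Mg]Br)N(C)OC)cc1Oc1ccc(CCI)c(O[Si](C)(C)C(C)(C)C)c1OC | intermediate
17 | 5-{3-[3-(tert-butyldimethylsilyloxy)-4-(2-iodoethyl)-2-methoxyphenoxy]-4-methoxyphenyl}pent-1-en-3-one (iodoethyl vinyl ketone, precursor of the key step) | COc1ccc(CCC(=O)C=C)cc1Oc1ccc(CCI)c(O[Si](C)(C)C(C)(C)C)c1OC | intermediate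
18 | O-(tert-butyldimethylsilyl)juglanin A (product of the key step) | COc1ccc2cc1Oc1ccc(c(O[Si](C)(C)C(C)(C)C)c1OC)CCCCC(=O)CC2 | intermediate
19 | juglanin A | COc1ccc2cc1Oc1ccc(c(O)c1OC)CCCCC(=O)CC2 | target

## Step count and least certain steps

Total step count: 11. Longest linear sequence: 11 steps (1 to 19); the route is linear, with 5, 7 and 15 entering as purchased reagents.

Step 10 (key step). The C2 radical may take hydrogen before the ring closes, or the C4 radical may add to a second vinyl ketone, because a 15-membered ring holding two arenes closes slowly. The fallback closes the same C2–C3 bond by metathesis and sets out from 11.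
- Allylmagnesium bromide in THF at −40 °C would convert the amide of 11 into the allyl ketone diene F1, with a cold acidic quench to avoid conjugation of the β,γ-enone.
- (H2IMes)(PCy3)Cl2Ru=CHPh, the second-generation Grubbs catalyst, at about 1 mM in CH2Cl2 would join the two allyl termini with loss of ethylene and give the macrocyclic C2=C3 alkene F2; either alkene geometry is acceptable.
- Hydrogenation (H2, palladium on carbon, EtOAc) would saturate the alkene and come back to the route at 18.

Step 9. The Grignard reagent may react at the iodide (elimination towards a styrene, or halide exchange), and the hydroxylamine may add in conjugate fashion to the vinyl ketone if the quench is slow. The fallback carries C2 as a sulfonate through the Grignard step and introduces iodine last; it sets out from 13.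
- TsCl, Et3N and catalytic DMAP in CH2Cl2 would give the tosylate F3.
- Vinylmagnesium bromide 15 with the same cold acidic quench would give the vinyl ketone tosylate F4.
- Finkelstein exchange (NaI, acetone, 50 °C, with NaHCO3) would come back to the route at 17.

Step 3. A second arylation of the product phenol, or slow coupling of two ortho-substituted partners, may lower the conversion. The fallback desymmetrises the diol before the coupling and sets out from 5 and 7.
- Mono-allylation of 5 (K2CO3, acetone, 7 as the limiting reagent) would give 3-(allyloxy)-2-methoxyphenol F5.
- Ullmann coupling of F5 with 4 under the same CuI conditions can arylate only once; it comes back to the route at 8 and absorbs step 4.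

Step 5. Part of the allyl group may migrate on to the para carbon through the blocked ortho position, the N-methoxy amide may degrade at 190 °C, or the ortho-allyl phenol may close to a methyl dihydrobenzofuran. The fallback builds the two-carbon arm without a rearrangement; it sets out from 6 and replaces steps 4 to 7 with the same number of operations.
- Magnesium-mediated ortho-formylation (MgCl2, Et3N, paraformaldehyde, MeCN, reflux), which can only occur at the free carbon beside the hydroxyl, would give the salicylaldehyde F6.
- Silylation (TBSCl, imidazole, DMF) would give the silyl ether aldehyde F7.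
- Wittig methylenation (Ph3PCH3Br, KN(SiMe3)2, THF, −78 to 0 °C) would give the styrene F8.
- Anti-Markovnikov hydroboration (9-BBN, THF, then NaBO3·4H2O) would come back to the route at 13.

Step 7. Ozone may attack the electron-rich arenes once the alkene is consumed, and the silyl group may be lost or shifted to the new alkoxide during the borohydride stage. The fallback avoids ozone and sets out from 11.
- Dihydroxylation (OsO4 catalytic, NMO, acetone–water) would give the racemic diol F9.
- NaIO4 in THF–water would cleave it to the arylacetaldehyde F10.
- Reduction with NaBH4 in MeOH at −20 °C would come back to the route at 13.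

## Further compounds

F1 | step 10 | 1-{3-[3-(tert-butyldimethylsilyloxy)-2-methoxy-4-(prop-2-en-1-yl)phenoxy]-4-methoxyphenyl}hex-5-en-3-one (allyl ketone diene) | COc1ccc(CCC(=O)CC=C)cc1Oc1ccc(CC=C)c(O[Si](C)(C)C(C)(C)C)c1OC
F2 | step 10 | 2,3-didehydro derivative of 18: macrocyclic C2=C3 alkene, mixture of alkene geometries | COc1ccc2cc1Oc1ccc(c(O[Si](C)(C)C(C)(C)C)c1OC)CC=CCC(=O)CC2
F3 | step 9 | 4-methylbenzenesulfonate (tosylate) of 13 | COc1ccc(CCC(=O)N(C)OC)cc1Oc1ccc(CCOS(=O)(=O)c2ccc(C)cc2)c(O[Si](C)(C)C(C)(C)C)c1OC
F4 | step 9 | vinyl ketone tosylate: analogue of 17 with 4-methylbenzenesulfonyloxy in place of iodine | COc1ccc(CCC(=O)C=C)cc1Oc1ccc(CCOS(=O)(=O)c2ccc(C)cc2)c(O[Si](C)(C)C(C)(C)C)c1OC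
F5 | step 3 | 3-(allyloxy)-2-methoxyphenol | COc1c(O)cccc1OCC=C
F6 | step 5 | 3-[3-(4-formyl-3-hydroxy-2-methoxyphenoxy)-4-methoxyphenyl]-N-methoxy-N-methylpropanamide | COc1ccc(CCC(=O)N(C)OC)cc1Oc1ccc(C=O)c(O)c1OC
F7 | step 5 | tert-butyldimethylsilyl ether of F6 | COc1ccc(CCC(=O)N(C)OC)cc1Oc1ccc(C=O)c(O[Si](C)(C)C(C)(C)C)c1OC
F8 | step 5 | 3-{3-[3-(tert-butyldimethylsilyloxy)-4-ethenyl-2-methoxyphenoxy]-4-methoxyphenyl}-N-methoxy-N-methylpropanamide | COc1ccc(CCC(=O)N(C)OC)cc1Oc1ccc(C=C)c(O[Si](C)(C)C(C)(C)C)c1OC
F9 | step 7 | 3-{3-[3-(tert-butyldimethylsilyloxy)-4-(2,3-dihydroxypropyl)-2-methoxyphenoxy]-4-methoxyphenyl}-N-methoxy-N-methylpropanamide (racemic) | COc1ccc(CCC(=O)N(C)OC)cc1Oc1ccc(CC(O)CO)c(O[Si](C)(C)C(C)(C)C)c1OC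
F10 | step 7 | 3-{3-[3-(tert-butyldimethylsilyloxy)-2-methoxy-4-(2-oxoethyl)phenoxy]-4-methoxyphenyl}-N-methoxy-N-methylpropanamide | COc1ccc(CCC(=O)N(C)OC)cc1Oc1ccc(CC=O)c(O[Si](C)(C)C(C)(C)C)c1OC
A1 | alternative 1 | 3-{3-(benzyloxy)-4-[4-(2-(but-3-yn-1-yl)-1,3-dioxolan-2-yl)butyl]-2-methoxyphenoxy}-4-methoxy-2H-pyran-2-one | COC1=C(Oc2ccc(CCCCC3(CCC#C)OCCO3)c(OCc3ccccc3)c2OC)C(=O)OC=C1
A2 | alternative 1 | O-benzyl juglanin A ethylene ketal | COc1ccc2cc1Oc1ccc(c(OCc3ccccc3)c1OC)CCCCC1(OCCO1)CC2
A3 | alternative 2 | tert-butyl({7-[4-(5-bromo-2-methoxyphenoxy)-3-methoxy-2-(methoxymethoxy)phenyl]hept-1-en-3-yl}oxy)dimethylsilane (racemic) | COCOc1c(CCCCC(O[Si](C)(C)C(C)(C)C)C=C)ccc(Oc2cc(Br)ccc2OC)c1OC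
A4 | alternative 2 | B-alkyl-9-borabicyclo[3.3.1]nonane from hydroboration of A3 at C7 (racemic) | COCOc1c(CCCCC(O[Si](C)(C)C(C)(C)C)CCB2C3CCCC2CCC3)ccc(Oc2cc(Br)ccc2OC)c1OC
A5 | alternative 2 | macrocyclic C5 tert-butyldimethylsilyl ether with methoxymethyl ether on ring B (racemic) | COc1ccc2cc1Oc1ccc(c(OCOC)c1OC)CCCCC(O[Si](C)(C)C(C)(C)C)CC2
A6 | alternative 3 | 5-{3-[3-(benzyloxy)-4-(but-3-en-1-yl)-2-methoxyphenoxy]-4-methoxyphenyl}pent-1-en-3-one | COc1ccc(CCC(=O)C=C)cc1Oc1ccc(CCC=C)c(OCc2ccccc2)c1OC
A7 | alternative 3 | macrocyclic (E)-C3=C4 enone benzyl ether | COc1ccc2cc1Oc1ccc(c(OCc3ccccc3)c1OC)CC/C=C/C(=O)CC2
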